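**Retrosynthetic overview**
- The target comes from a 2-alkyl-5-methylfuran in one flask: acid hydrolysis opens the furan to the C10/C13 1,4-diketone, and an (S)-selective alcohol dehydrogenase then reduces only the methyl ketone (C13).
- The same acid closes the phthalide lactone from an (S)-γ-hydroxy diethylbenzamide and frees the phenol. This lactone is the only ring formed, and it is formed last; the furan is the only ring opened.
- C3 is set by asymmetric transfer hydrogenation of an aryl ketone. The ketone comes from an ortho-lithiated N,N-diethyl-2-methoxy-4-silyloxybenzamide and the Weinreb amide of 10-(5-methylfuran-2-yl)decanoic acid.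
- The Weinreb amide comes from 2-methylfuran (C5 lithiation, alkylation with 1,9-dibromononane, Grignard carbamoylation). The benzamide comes from 4-bromo-3-methoxyphenol (silylation, Br–Li exchange, carbamoylation).

Assumption: the target is treated as the open-chain γ-hydroxy ketone as drawn (its lactol tautomer is not counted separately), and ADH-A from Rhodococcus ruber is used as a purchased recombinant lyophilisate.

**Route**

Step 1
Reactants: 1 2-methylfuran; 2 1,9-dibromononane
Product: 4 2-(9-bromononyl)-5-methylfuran, via 5-methyl-2-furyllithium 3 (not isolated)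
Conditions: n-BuLi (1.0 equiv), THF, 0 °C to rt, 2 h; then added to 2 (3 equiv), THF, −78 °C to rt, 12 h
Reagents that add atoms: 1,9-dibromononane, BrCCCCCCCCCBr
Why: n-BuLi deprotonates 2-methylfuran only at its free α-position and the furyllithium displaces one bromide of the symmetric dibromide (heteroaryl lithiation–SN2 alkylation), the threefold excess of 2 suppressing double substitution; no stereocentre is formed.

Step 2
Reactants: 4 2-(9-bromononyl)-5-methylfuran; 5 N,N'-dimethoxy-N,N'-dimethylurea
Product: 7 N-methoxy-N-methyl-10-(5-methylfuran-2-yl)decanamide, via [9-(5-methylfuran-2-yl)nonyl]magnesium bromide 6 (not isolated)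
Conditions: Mg (1.5 equiv), cat. I2, THF, 40 °C; then 5 (1.5 equiv), THF, 0 °C to rt; AcOH quench
Reagents that add atoms: N,N'-dimethoxy-N,N'-dimethylurea, CON(C)C(=O)N(C)OC
Why: Grignard formation followed by a single acyl substitution on the urea (Whipple–Reich Weinreb amide synthesis) works because the magnesium-chelated tetrahedral adduct survives until the quench, so no ketone forms, and the 2,5-dialkylfuran is inert to the Grignard reagent.

Step 3
Reactants: 8 4-bromo-3-methoxyphenol; 9 tert-butyldimethylsilyl chloride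
Product: 10 (4-bromo-3-methoxyphenoxy)(tert-butyl)dimethylsilane
Conditions: TBSCl (1.1 equiv), imidazole (2.2 equiv), DMF, rt, 3 h
Reagents that add atoms: tert-butyldimethylsilyl chloride, CC(C)(C)[Si](C)(C)Cl
Why: Imidazole-promoted silylation of the only OH (silyl ether protection) gives an ether that does not direct lithiation, shields both flanking ring positions, and is later lost in hot aqueous acid.

Step 4
Reactants: 10 (4-bromo-3-methoxyphenoxy)(tert-butyl)dimethylsilane; 11 N,N-diethylcarbamoyl chloride
Product: 13 N,N-diethyl-2-methoxy-4-[(tert-butyldimethylsilyl)oxy]benzamide, via 2-methoxy-4-silyloxyphenyllithium 12 (not isolated)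
Conditions: n-BuLi (1.05 equiv), THF, −78 °C, 20 min; then ClC(O)NEt2 (1.5 equiv), −78 °C to rt
Reagents that add atoms: N,N-diethylcarbamoyl chloride, CCN(CC)C(Cl)=O
Why: Bromine–lithium exchange at −78 °C outruns any deprotonation and fixes the carbon that will carry the carboxamide (ortho to OMe, para to the silyloxy group), and the aryllithium is trapped by the carbamoyl chloride (acyl substitution) to a tertiary amide that resists further addition at this temperature.

Step 5
Reactants: 13 N,N-diethyl-2-methoxy-4-[(tert-butyldimethylsilyl)oxy]benzamide; 7 N-methoxy-N-methyl-10-(5-methylfuran-2-yl)decanamide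
Product: 15 N,N-diethyl-2-methoxy-6-[10-(5-methylfuran-2-yl)decanoyl]-4-[(tert-butyldimethylsilyl)oxy]benzamide, via ortho-lithiated benzamide 14 (not isolated)
Conditions: s-BuLi (1.15 equiv), TMEDA (1.2 equiv), THF, −78 °C, 1 h; then 7 (1.0 equiv), −78 to −40 °C; AcOH quench
Reagents that add atoms: N-methoxy-N-methyl-10-(5-methylfuran-2-yl)decanamide, Cc1ccc(CCCCCCCCCC(=O)N(C)OC)o1
Why: Directed ortho-metalation (Snieckus) puts lithium on the only free position ortho to the tertiary amide (the other ortho position carries OMe and the remaining ring CH groups flank the bulky silyl ether), and the aryllithium adds once to the Weinreb amide through its chelated adduct to give the aryl ketone, the α-blocked furan being inert.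

Step 6
Reactants: 15 N,N-diethyl-2-methoxy-6-[10-(5-methylfuran-2-yl)decanoyl]-4-[(tert-butyldimethylsilyl)oxy]benzamide
Product: 16 (S)-N,N-diethyl-2-[1-hydroxy-10-(5-methylfuran-2-yl)decyl]-6-methoxy-4-[(tert-butyldimethylsilyl)oxy]benzamide
Conditions: RuCl[(S,S)-TsDPEN](p-cymene) (2 mol %), HCO2H/Et3N (5:2), DMF, 35 °C, 24 h
Reagents that add atoms: none
Why: Noyori–Ikariya asymmetric transfer hydrogenation of an aryl alkyl ketone, in which the hydride formed from RuCl[(S,S)-TsDPEN](p-cymene) attacks the face that gives the (S)-benzylic alcohol (same sense as acetophenone to (S)-1-phenylethanol), sets the future C3 while amide, furan and silyl ether are untouched.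

Step 7
Reactants: 16 (S)-N,N-diethyl-2-[1-hydroxy-10-(5-methylfuran-2-yl)decyl]-6-methoxy-4-[(tert-butyldimethylsilyl)oxy]benzamide
Product: 19 (S)-5-hydroxy-3-[(S)-13-hydroxy-10-oxotetradecyl]-7-methoxyisobenzofuran-1(3H)-one, via silyl furan lactone 17 (not isolated), via diketone phenol 18 (not isolated)
Conditions: 2 M HCl, i-PrOH/H2O (1:1), 75 °C, 6 h; then KOH/K2HPO4 to pH 7.5, NAD+ (1 mM), ADH-A from Rhodococcus ruber (lyophilised cells), i-PrOH (30% v/v), 30 °C, 24–48 h
Reagents that add atoms: water, O
Why: Hot aqueous acid lactonises the γ-hydroxy amide with retention at C3, cleaves the aryl silyl ether and hydrolyses the 2,5-dialkylfuran to the 1,4-diketone (dearomatising furan hydrolysis, reverse Paal–Knorr), and after neutralisation the Prelog-selective alcohol dehydrogenase, which accepts only ketones with one small substituent, transfers hydride from 2-propanol to the Re face of the methyl ketone alone and so sets C13 as (S) while the C10 ketone between two long chains is not a substrate.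

**Compound list**

1 | 2-methylfuran | Cc1ccco1 | starting material
2 | 1,9-dibromononane | BrCCCCCCCCCBr | starting material
3 | 5-methyl-2-furyllithium | Cc1ccc([Li])o1 | intermediate
4 | 2-(9-bromononyl)-5-methylfuran | Cc1ccc(CCCCCCCCCBr)o1 | intermediate
5 | N,N'-dimethoxy-N,N'-dimethylurea | CON(C)C(=O)N(C)OC | starting material
6 | [9-(5-methylfuran-2-yl)nonyl]magnesium bromide | Cc1ccc(CCCCCCCCC[Mg]Br)o1 | intermediate
7 | N-methoxy-N-methyl-10-(5-methylfuran-2-yl)decanamide | Cc1ccc(CCCCCCCCCC(=O)N(C)OC)o1 | intermediate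
8 | 4-bromo-3-methoxyphenol | COc1cc(O)ccc1Br | starting material
9 | tert-butyldimethylsilyl chloride | CC(C)(C)[Si](C)(C)Cl | starting material
10 | (4-bromo-3-methoxyphenoxy)(tert-butyl)dimethylsilane | COc1cc(O[Si](C)(C)C(C)(C)C)ccc1Br | intermediate
11 | N,N-diethylcarbamoyl chloride | CCN(CC)C(Cl)=O | starting material
12 | 2-methoxy-4-[(tert-butyldimethylsilyl)oxy]phenyllithium | COc1cc(O[Si](C)(C)C(C)(C)C)ccc1[Li] | intermediate
13 | N,N-diethyl-2-methoxy-4-[(tert-butyldimethylsilyl)oxy]benzamide | CCN(CC)C(=O)c1ccc(O[Si](C)(C)C(C)(C)C)cc1OC | intermediate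
14 | N,N-diethyl-2-lithio-6-methoxy-4-[(tert-butyldimethylsilyl)oxy]benzamide | CCN(CC)C(=O)c1c([Li])cc(O[Si](C)(C)C(C)(C)C)cc1OC | intermediate
15 | N,N-diethyl-2-methoxy-6-[10-(5-methylfuran-2-yl)decanoyl]-4-[(tert-butyldimethylsilyl)oxy]benzamide | CCN(CC)C(=O)c1c(OC)cc(O[Si](C)(C)C(C)(C)C)cc1C(=O)CCCCCCCCCc1ccc(C)o1 | intermediate
16 | (S)-N,N-diethyl-2-[1-hydroxy-10-(5-methylfuran-2-yl)decyl]-6-methoxy-4-[(tert-butyldimethylsilyl)oxy]benzamide | CCN(CC)C(=O)c1c(OC)cc(O[Si](C)(C)C(C)(C)C)cc1[C@@H](O)CCCCCCCCCc1ccc(C)o1 | intermediate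
17 | (S)-5-[(tert-butyldimethylsilyl)oxy]-7-methoxy-3-[9-(5-methylfuran-2-yl)nonyl]isobenzofuran-1(3H)-one | COc1cc(O[Si](C)(C)C(C)(C)C)cc2c1C(=O)O[C@H]2CCCCCCCCCc1ccc(C)o1 | intermediate
18 | (S)-3-(10,13-dioxotetradecyl)-5-hydroxy-7-methoxyisobenzofuran-1(3H)-one | COc1cc(O)cc2c1C(=O)O[C@H]2CCCCCCCCCC(=O)CCC(C)=O | intermediate
19 | (S)-5-hydroxy-3-[(S)-13-hydroxy-10-oxotetradecyl]-7-methoxyisobenzofuran-1(3H)-one | COc1cc(O)cc2c1C(=O)O[C@H]2CCCCCCCCCC(=O)CC[C@H](C)O | target

**Step count and risks**

Total steps: 7. Longest linear sequence: 5 steps (8 → 10 → 13 → 15 → 16 → 19, or equally 1 → 4 → 7 → 15 → 16 → 19).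

The three steps most likely to fail:

Step 7. The enzyme must work in the neutralised crude of the acid stage and must distinguish the two ketones of 18; the diketone may also suffer in hot acid. The fallback takes C13 from the chiral pool and replaces the furan by an alkynol; it sets out from 2 and comes back at 19. Bought (S)-pent-4-yn-2-ol is silylated (TBSCl, imidazole) to (S)-tert-butyldimethyl(pent-4-yn-2-yloxy)silane F3. Its lithium acetylide (n-BuLi, THF/DMPU) is alkylated with excess 2 to (S)-[(14-bromotetradec-4-yn-2-yl)oxy](tert-butyl)dimethylsilane F4. F4 is carried through the chemistry of steps 2, 5 and 6 (Mg then 5; addition of 14; the same transfer hydrogenation) to the alkynyl Weinreb amide F5, the alkynyl keto amide F6 and the alkynyl hydroxy amide F7. 2 M HCl in i-PrOH/H2O at 60 °C then lactonises and removes both silyl groups to give the alkynol phthalide F8. NaAuCl4 (2 mol %) in wet MeCN brings about 5-endo-dig attack of the C13 hydroxyl on the alkyne and hydration of the resulting 2,3-dihydrofuran, which places the ketone at C10 only and gives 19.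

Step 5. The basic aryllithium 14 may enolise 7 instead of adding, and both fragments are then lost. The fallback reverses the polarity; it sets out from 14 and comes back at 15. 14 is quenched with the urea 5 (no α-hydrogens) to give N,N-diethyl-2-methoxy-6-[methoxy(methyl)carbamoyl]-4-[(tert-butyldimethylsilyl)oxy]benzamide F1. The less basic Grignard reagent 6 (made from 4) is then added to F1 at 0 °C to give 15.

Step 6. The ketone sits next to a twisted ortho-diethylamide, so the transfer hydrogenation may be slow or give eroded ee, and the sense of induction is assigned by analogy. The fallback sets C3 in a C–C bond formation instead of a reduction; it sets out from 14 and comes back at 16. 14 is quenched with DMF to give N,N-diethyl-2-formyl-6-methoxy-4-[(tert-butyldimethylsilyl)oxy]benzamide F2. The Grignard reagent 6 is then added to F2 in the presence of Ti(OiPr)4 (excess) and catalytic (S)-3-(3,5-diphenylphenyl)-H8-BINOL in CH2Cl2 at 0 °C. By analogy with benzaldehyde the (S)-ligand should give the (S)-carbinol 16; this is to be confirmed on the first run.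

**Further compounds**

F1 | step 5 | N,N-diethyl-2-methoxy-6-[methoxy(methyl)carbamoyl]-4-[(tert-butyldimethylsilyl)oxy]benzamide | CCN(CC)C(=O)c1c(OC)cc(O[Si](C)(C)C(C)(C)C)cc1C(=O)N(C)OC
F2 | step 6 | N,N-diethyl-2-formyl-6-methoxy-4-[(tert-butyldimethylsilyl)oxy]benzamide | CCN(CC)C(=O)c1c(OC)cc(O[Si](C)(C)C(C)(C)C)cc1C=O
F3 | step 7 | (S)-tert-butyldimethyl(pent-4-yn-2-yloxy)silane | C#CC[C@H](C)O[Si](C)(C)C(C)(C)C
F4 | step 7 | (S)-[(14-bromotetradec-4-yn-2-yl)oxy](tert-butyl)dimethylsilane | BrCCCCCCCCCC#CC[C@H](C)O[Si](C)(C)C(C)(C)C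
F5 | step 7 | (S)-14-[(tert-butyldimethylsilyl)oxy]-N-methoxy-N-methylpentadec-11-ynamide | CON(C)C(=O)CCCCCCCCCC#CC[C@H](C)O[Si](C)(C)C(C)(C)C
F6 | step 7 | N,N-diethyl-2-methoxy-4-[(tert-butyldimethylsilyl)oxy]-6-[(S)-14-[(tert-butyldimethylsilyl)oxy]pentadec-11-ynoyl]benzamide | CCN(CC)C(=O)c1c(OC)cc(O[Si](C)(C)C(C)(C)C)cc1C(=O)CCCCCCCCCC#CC[C@H](C)O[Si](C)(C)C(C)(C)C
F7 | step 7 | N,N-diethyl-2-[(1S,14S)-14-[(tert-butyldimethylsilyl)oxy]-1-hydroxypentadec-11-yn-1-yl]-6-methoxy-4-[(tert-butyldimethylsilyl)oxy]benzamide | CCN(CC)C(=O)c1c(OC)cc(O[Si](C)(C)C(C)(C)C)cc1[C@@H](O)CCCCCCCCCC#CC[C@H](C)O[Si](C)(C)C(C)(C)C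
F8 | step 7 | (S)-5-hydroxy-3-[(S)-13-hydroxytetradec-10-yn-1-yl]-7-methoxyisobenzofuran-1(3H)-one | COc1cc(O)cc2c1C(=O)O[C@H]2CCCCCCCCCC#CC[C@H](C)O
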